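**Retrosynthetic overview**

1. Feature: in ring A (C1–C2=C3–C3a–C6a–C7) the C7 carboxyl is γ,δ-unsaturated through C2=C3, so the C1–C7 bond between the two quaternary carbons is a [3,3] retron. It leads back to a trans-fused cyclopenta-δ-lactone with its ring oxygen on C3 and an E-trienyl arm on C3.
2. Lactone: C3 is set by MeCeCl2 addition to a trienyl ketone, followed by lactonisation onto the C7 ester. The trienyl arm is built on the substrate from an alkynyl carbinol by syn protoboration and Suzuki coupling with a dienyl iodide (ethyl cis to C3).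
3. Ring B is made first, from (R)-4-silyloxycyclopentenone. A dithianyl group (masked C3 aldehyde) added at C3a directs, by anti induction, the acetate arm on C6a and the methyl on C4; an enol triflate then fixes C5=C6 and takes the C6 methyl.
4. Ring order: ring B (chiral pool), then the temporary lactone ring, then ring A in the key step.

Key step: step 13

Remark: atoms carry the labels of the target (ring A: C1, C2, C3, C3a, C6a, C7; ring B: C3a, C4, C5, C6, C6a) from the dithianyl enone of step 3 onward, and C7 is deliberately carried as both epimers once its methyl is in place, because step 13 makes it trigonal.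

**Route**

Step 1
Reactants: 1 (E)-cinnamaldehyde
Product: 2 [(1E)-but-1-en-3-yn-1-yl]benzene
Conditions: Me3SiCHN2, LiN(iPr)2, THF, −78 °C to rt
Reagents that add atoms: (trimethylsilyl)diazomethane, C[Si](C)(C)C=[N+]=[N-]
Why: Colvin rearrangement: the lithiated diazo reagent adds to the aldehyde, silanolate is lost and the resulting alkylidene carbene shifts hydrogen to give the terminal alkyne, without the methanol adducts that enals give under Ohira–Bestmann conditions and without touching the E-styryl alkene.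

Step 2
Reactants: 2 [(1E)-but-1-en-3-yn-1-yl]benzene
Product: 4 [(1E,3E)-4-iodo-3-methylbuta-1,3-dien-1-yl]benzene, via alkenyldimethylalane 3 (not isolated)
Conditions: AlMe3, Cp2ZrCl2 (0.2 equiv), CH2Cl2, 0 °C to rt; then I2, THF, −30 °C
Reagents that add atoms: trimethylaluminium, C[Al](C)C; iodine, II
Why: Negishi carboalumination (Cp2ZrCl2-catalysed) adds methyl and aluminium syn across the terminal alkyne with methyl on the internal carbon, and iodinolysis with retention should give the E,E-dienyl iodide.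

Step 3
Reactants: 5 (4R)-4-[tert-butyl(dimethyl)silyl]oxycyclopent-2-en-1-one; 6 1,3-dithiane
Product: 8 (4R)-4-(1,3-dithian-2-yl)cyclopent-2-en-1-one, via conjugate adduct 7 (not isolated)
Conditions: 6, n-BuLi, THF, −30 °C; HMPA, then 5, −78 °C; AcOH; then DBU, CH2Cl2, 0 °C
Reagents that add atoms: none
Why: In the presence of HMPA the 2-lithiodithiane adds 1,4 (Michael addition) anti to the silyloxy group, which fixes C3a and brings in C3 as a masked aldehyde, and E1cB loss of silanol with DBU then moves the enone so that the new group sits on its γ-carbon.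

Step 4
Reactants: 8 (4R)-4-(1,3-dithian-2-yl)cyclopent-2-en-1-one; 9 methyl bromoacetate
Product: 11 methyl 2-[(1R,5S)-5-(1,3-dithian-2-yl)-2-oxocyclopent-3-en-1-yl]acetate, via lithium dienolate 10 (not isolated)
Conditions: LiN(iPr)2, THF, −78 °C; then 9, −78 to −40 °C
Reagents that add atoms: none
Why: Kinetic deprotonation at the α′ carbon (C6a) and SN2 alkylation of the cross-conjugated enolate should occur anti to the adjacent dithianyl group, giving the trans C3a/C6a relationship.

Step 5
Reactants: 11 methyl 2-[(1R,5S)-5-(1,3-dithian-2-yl)-2-oxocyclopent-3-en-1-yl]acetate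
Product: 13 methyl 2-[5-(1,3-dithian-2-yl)-4-methyl-2-(trifluoromethylsulfonyloxy)cyclopent-2-en-1-yl]acetate, via lithium enolate 12 (not isolated)
Conditions: Me2CuLi (from CuI, MeLi), Et2O/THF, −78 °C; then Comins' reagent, −78 to 0 °C
Reagents that add atoms: lithium dimethylcuprate, [Li+].C[Cu-]C; N-(5-chloropyridin-2-yl)-1,1,1-trifluoro-N-(trifluoromethylsulfonyl)methanesulfonamide (Comins' reagent), O=S(=O)(N(c1ccc(Cl)cn1)S(=O)(=O)C(F)(F)F)C(F)(F)F
Why: Conjugate addition of Me2CuLi to the β-carbon (C4) anti to the neighbouring dithianyl group sets the C4 methyl trans to it, and O-triflation of the regiodefined enolate fixes the alkene between C5 and C6.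

Step 6
Reactants: 13 methyl 2-[5-(1,3-dithian-2-yl)-4-methyl-2-(trifluoromethylsulfonyloxy)cyclopent-2-en-1-yl]acetate
Product: 14 methyl 2-[5-(1,3-dithian-2-yl)-2,4-dimethylcyclopent-2-en-1-yl]acetate
Conditions: Me2CuLi (3 equiv), THF, −15 °C
Reagents that add atoms: lithium dimethylcuprate, [Li+].C[Cu-]C
Why: Organocuprate cross-coupling with the enol triflate replaces OTf by methyl without moving the alkene, completing ring B (C5=C6, C6 methyl); the ester and dithiane are inert at this temperature.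

Step 7
Reactants: 14 methyl 2-[5-(1,3-dithian-2-yl)-2,4-dimethylcyclopent-2-en-1-yl]acetate
Product: 16 methyl 2-[5-(1,3-dithian-2-yl)-2,4-dimethylcyclopent-2-en-1-yl]propanoate, via lithium ester enolate 15 (not isolated)
Conditions: LiN(iPr)2, THF, −78 °C; then MeI, −78 to −20 °C
Reagents that add atoms: iodomethane, CI
Why: Enolate alkylation at the only acidic site, the ester α-carbon, installs the C7 methyl; its configuration is not controlled and need not be, since C7 becomes trigonal in step 13.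

Step 8
Reactants: 16 methyl 2-[5-(1,3-dithian-2-yl)-2,4-dimethylcyclopent-2-en-1-yl]propanoate
Product: 17 methyl 2-(5-formyl-2,4-dimethylcyclopent-2-en-1-yl)propanoate
Conditions: MeI, CaCO3, MeCN/H2O, 45 °C
Reagents that add atoms: water, O
Why: S-Alkylation of the dithiane and buffered hydrolysis unmask the C3 aldehyde without acid or oxidant, so the trisubstituted alkene survives and C3a stays in its preferred trans arrangement.

Step 9
Reactants: 17 methyl 2-(5-formyl-2,4-dimethylcyclopent-2-en-1-yl)propanoate; 18 but-1-yne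
Product: 19 methyl 2-[5-(1-hydroxypent-2-yn-1-yl)-2,4-dimethylcyclopent-2-en-1-yl]propanoate
Conditions: 18, n-BuLi, THF, −78 °C; then 17, −78 °C
Reagents that add atoms: none
Why: 1,2-Addition of but-1-ynyllithium to the aldehyde at −78 °C is much faster than attack on the α-branched ester; the new carbinol centre is a mixture that is erased by the oxidation of step 11.

Step 10
Reactants: 19 methyl 2-[5-(1-hydroxypent-2-yn-1-yl)-2,4-dimethylcyclopent-2-en-1-yl]propanoate; 4 [(1E,3E)-4-iodo-3-methylbuta-1,3-dien-1-yl]benzene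
Product: 21 methyl 2-{5-[(2E,4E,6E)-3-ethyl-1-hydroxy-5-methyl-7-phenylhepta-2,4,6-trien-1-yl]-2,4-dimethylcyclopent-2-en-1-yl}propanoate, via alkenylboronate 20 (not isolated)
Conditions: B2pin2, CuCl (5 mol %), Xantphos, NaOtBu (10 mol %), MeOH, THF, rt; silica plug; then 4, Pd(PPh3)4 (5 mol %), K3PO4, THF/H2O, 45 °C
Reagents that add atoms: bis(pinacolato)diboron, CC1(C)OB(OC1(C)C)B1OC(C)(C)C(C)(C)O1 (boron is present only in 20)
Why: CuCl-catalysed protoboration adds H and Bpin syn across the alkyne with boron on the carbon distal to the carbinol (steric and electronic bias of propargylic alcohols), so ethyl ends cis to C3, and Pd(PPh3)4-catalysed Suzuki–Miyaura coupling with 4 then proceeds with retention at both partners to give the E,E,E-triene.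

Step 11
Reactants: 21 methyl 2-{5-[(2E,4E,6E)-3-ethyl-1-hydroxy-5-methyl-7-phenylhepta-2,4,6-trien-1-yl]-2,4-dimethylcyclopent-2-en-1-yl}propanoate
Product: 22 methyl 2-{5-[(2E,4E,6E)-3-ethyl-5-methyl-7-phenylhepta-2,4,6-trienoyl]-2,4-dimethylcyclopent-2-en-1-yl}propanoate
Conditions: Dess–Martin periodinane, NaHCO3, CH2Cl2, 0 °C
Reagents that add atoms: none
Why: Dess–Martin oxidation of the allylic secondary alcohol under buffered, non-epimerising conditions should give the conjugated trienone with the alkene geometry intact.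

Step 12
Reactants: 22 methyl 2-{5-[(2E,4E,6E)-3-ethyl-5-methyl-7-phenylhepta-2,4,6-trienoyl]-2,4-dimethylcyclopent-2-en-1-yl}propanoate
Product: 24 (1S,4aS,7R,7aS)-1-[(1E,3E,5E)-2-ethyl-4-methyl-6-phenylhexa-1,3,5-trien-1-yl]-1,4,5,7-tetramethyl-4,4a,7,7a-tetrahydrocyclopenta[c]pyran-3(1H)-one as both C4 epimers (C4 of this name is C7 of the target), via tertiary alkoxide 23 (not isolated)
Conditions: MeLi, CeCl3, THF, −78 °C; then KOtBu (0.2 equiv), THF, 0 °C
Reagents that add atoms: methyllithium, [Li]C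
Why: MeCeCl2 adds 1,2 to the ketone (not to the ester, and without enolisation) and, by the Felkin–Anh model, anti to the bulkier C6a branch with C3a–H beside the trienyl group, which places the C3 methyl cis and the trienyl arm trans to C4; alkoxide-catalysed transesterification onto the methyl ester then closes the trans-fused δ-lactone, and any C3 epimer is removed here.

Step 13
Reactants: 24 (1S,4aS,7R,7aS)-1-[(1E,3E,5E)-2-ethyl-4-methyl-6-phenylhexa-1,3,5-trien-1-yl]-1,4,5,7-tetramethyl-4,4a,7,7a-tetrahydrocyclopenta[c]pyran-3(1H)-one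
Product: 27 (1R,3aR,4R,5S,7aS)-5-ethyl-1,3,4,7-tetramethyl-5-[(1E,3E)-2-methyl-4-phenylbuta-1,3-dien-1-yl]-3a,4,5,7a-tetrahydro-1H-indene-4-carboxylic acid (the target), via silyl ketene acetal 25 (not isolated), via silyl ester 26 (not isolated)
Conditions: LiN(SiMe3)2, Me3SiCl, Et3N, THF, −78 °C; then toluene, 110 °C; then 1 M HCl, THF, rt
Reagents that add atoms: chlorotrimethylsilane, C[Si](C)(C)Cl (silicon is present only in 25 and 26)
Why: LiN(SiMe3)2 removes the C7–H of the lactone and O-silylation gives ketene acetal 25, which on heating undergoes a concerted suprafacial [3,3] shift (the Ireland–Claisen rearrangement in its lactone form, known for 6-alkenyl δ-lactones) in which C7 bonds to C1 as the C3–O bond breaks and the alkene moves to C2–C3. Ring A (C1–C2–C3–C3a–C6a–C7) closes as a six-membered carbocycle by exchange of the O–C(O) unit of the lactone for C1–C2, and the C3a–C6a tether allows only a boat array with the trienyl arm axial on C3 over the ketene acetal. C7 is set because the new bond can form only on the lactone face that carries the trienyl arm (the face of C3a–H), which puts the carboxyl and the C1 dienyl arm cis on ring A. C1 is set by the E geometry of the C1–C2 alkene of 24 (ethyl cis to C3), which places ethyl inside the boat and the dienyl group outside. The step needs O-silylation and rearrangement to outrun ionisation of the tertiary allylic C–O bond; the basic aprotic medium and the ring-fixed ketene acetal geometry should secure this, while the trans-fused ring B adds strain to the boat and makes this the step at risk. Dilute acid then cleaves silyl ester 26 to acid 27.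

**Compound list**

1 | (E)-cinnamaldehyde | O=C/C=C/c1ccccc1 | starting material
2 | [(1E)-but-1-en-3-yn-1-yl]benzene | C#C/C=C/c1ccccc1 | intermediate
3 | dimethyl[(1E,3E)-2-methyl-4-phenylbuta-1,3-dien-1-yl]alane | C[Al](C)/C=C(C)/C=C/c1ccccc1 | intermediate (not isolated)
4 | [(1E,3E)-4-iodo-3-methylbuta-1,3-dien-1-yl]benzene | I/C=C(C)/C=C/c1ccccc1 | intermediate
5 | (4R)-4-[tert-butyl(dimethyl)silyl]oxycyclopent-2-en-1-one | O=C1C=C[C@H](O[Si](C)(C)C(C)(C)C)C1 | starting material
6 | 1,3-dithiane | C1CSCSC1 | starting material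
7 | (3R,4R)-3-(1,3-dithian-2-yl)-4-[tert-butyl(dimethyl)silyl]oxycyclopentan-1-one (trans) | O=C1C[C@@H](C2SCCCS2)[C@H](O[Si](C)(C)C(C)(C)C)C1 | intermediate (not isolated)
8 | (4R)-4-(1,3-dithian-2-yl)cyclopent-2-en-1-one | O=C1C=C[C@H](C2SCCCS2)C1 | intermediate
9 | methyl bromoacetate | COC(=O)CBr | starting material
10 | lithium 3-(1,3-dithian-2-yl)cyclopenta-1,4-dien-1-olate | [Li]OC1=C[C@@H](C2SCCCS2)C=C1 | intermediate (not isolated)
11 | methyl 2-[(1R,5S)-5-(1,3-dithian-2-yl)-2-oxocyclopent-3-en-1-yl]acetate (trans) | O=C1C=C[C@H](C2SCCCS2)[C@H]1CC(=O)OC | intermediate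
12 | methyl 2-[5-(1,3-dithian-2-yl)-2-(lithiooxy)-4-methylcyclopent-2-en-1-yl]acetate | [Li]OC1=C[C@@H](C)[C@H](C2SCCCS2)[C@H]1CC(=O)OC | intermediate (not isolated)
13 | methyl 2-[5-(1,3-dithian-2-yl)-4-methyl-2-(trifluoromethylsulfonyloxy)cyclopent-2-en-1-yl]acetate (dithianyl trans to both neighbours) | O=S(=O)(OC1=C[C@@H](C)[C@H](C2SCCCS2)[C@H]1CC(=O)OC)C(F)(F)F | intermediate
14 | methyl 2-[5-(1,3-dithian-2-yl)-2,4-dimethylcyclopent-2-en-1-yl]acetate (dithianyl trans to both neighbours) | CC1=C[C@@H](C)[C@H](C2SCCCS2)[C@H]1CC(=O)OC | intermediate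
15 | lithium 2-[5-(1,3-dithian-2-yl)-2,4-dimethylcyclopent-2-en-1-yl]-1-methoxyethen-1-olate | CC1=C[C@@H](C)[C@H](C2SCCCS2)[C@H]1C=C(O[Li])OC | intermediate (not isolated)
16 | methyl 2-[5-(1,3-dithian-2-yl)-2,4-dimethylcyclopent-2-en-1-yl]propanoate (both C7 epimers) | CC1=C[C@@H](C)[C@H](C2SCCCS2)[C@H]1C(C)C(=O)OC | intermediate
17 | methyl 2-(5-formyl-2,4-dimethylcyclopent-2-en-1-yl)propanoate (both C7 epimers) | CC1=C[C@@H](C)[C@H](C=O)[C@H]1C(C)C(=O)OC | intermediate
18 | but-1-yne | CCC#C | starting material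
19 | methyl 2-[5-(1-hydroxypent-2-yn-1-yl)-2,4-dimethylcyclopent-2-en-1-yl]propanoate (carbinol and C7 epimers) | CC1=C[C@@H](C)[C@H](C(O)C#CCC)[C@H]1C(C)C(=O)OC | intermediate
20 | methyl 2-{5-[(2Z)-1-hydroxy-3-(4,4,5,5-tetramethyl-1,3,2-dioxaborolan-2-yl)pent-2-en-1-yl]-2,4-dimethylcyclopent-2-en-1-yl}propanoate | CC1=C[C@@H](C)[C@H](C(O)/C=C(\CC)B2OC(C)(C)C(C)(C)O2)[C@H]1C(C)C(=O)OC | intermediate (not isolated)
21 | methyl 2-{5-[(2E,4E,6E)-3-ethyl-1-hydroxy-5-methyl-7-phenylhepta-2,4,6-trien-1-yl]-2,4-dimethylcyclopent-2-en-1-yl}propanoate | CC1=C[C@@H](C)[C@H](C(O)/C=C(CC)/C=C(C)/C=C/c2ccccc2)[C@H]1C(C)C(=O)OC | intermediate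
22 | methyl 2-{5-[(2E,4E,6E)-3-ethyl-5-methyl-7-phenylhepta-2,4,6-trienoyl]-2,4-dimethylcyclopent-2-en-1-yl}propanoate (both C7 epimers) | CC1=C[C@@H](C)[C@H](C(=O)/C=C(CC)/C=C(C)/C=C/c2ccccc2)[C@H]1C(C)C(=O)OC | intermediate
23 | tertiary alkoxide, drawn as the alcohol: methyl 2-{5-[(3E,5E,7E)-4-ethyl-2-hydroxy-6-methyl-8-phenylocta-3,5,7-trien-2-yl]-2,4-dimethylcyclopent-2-en-1-yl}propanoate | C[C@@](O)(/C=C(CC)/C=C(C)/C=C/c1ccccc1)[C@H]1[C@H](C)C=C(C)[C@@H]1C(C)C(=O)OC | intermediate (not isolated)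
24 | (1S,4aS,7R,7aS)-1-[(1E,3E,5E)-2-ethyl-4-methyl-6-phenylhexa-1,3,5-trien-1-yl]-1,4,5,7-tetramethyl-4,4a,7,7a-tetrahydrocyclopenta[c]pyran-3(1H)-one (trans-fused; both epimers at the lactone α-carbon) | C[C@]1(/C=C(CC)/C=C(C)/C=C/c3ccccc3)OC(=O)C(C)[C@H]2C(C)=C[C@@H](C)[C@H]12 | intermediate (key-step precursor)
25 | trimethylsilyl ketene acetal of 24 | C[C@]1(/C=C(CC)/C=C(C)/C=C/c3ccccc3)OC(O[Si](C)(C)C)=C(C)[C@H]2C(C)=C[C@@H](C)[C@H]12 | intermediate (not isolated)
26 | trimethylsilyl ester of 27 | CC[C@]1(/C=C(C)/C=C/c2ccccc2)C=C(C)[C@H]2[C@H](C)C=C(C)[C@@H]2[C@@]1(C)C(=O)O[Si](C)(C)C | intermediate (not isolated)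
27 | (1R,3aR,4R,5S,7aS)-5-ethyl-1,3,4,7-tetramethyl-5-[(1E,3E)-2-methyl-4-phenylbuta-1,3-dien-1-yl]-3a,4,5,7a-tetrahydro-1H-indene-4-carboxylic acid | CC[C@]1(/C=C(C)/C=C/c2ccccc2)C=C(C)[C@H]2[C@H](C)C=C(C)[C@@H]2[C@@]1(C)C(=O)O | target

**Step count and risks**

Total: 13 steps (two for dienyl iodide 4, eleven in the main line). Longest linear sequence: 11 steps (steps 3 to 13, from 5).

Step 13 (lactone Ireland–Claisen). The trans-fused cyclopentene holds the C3a–C6a torsion near 70°, and the boat array must accommodate this while a bond forms between two fully substituted carbons. If the barrier lies above the temperature at which ketene acetal 25 ionises at its tertiary trienylic C–O bond or eliminates, rearrangement will not compete. Fallback, setting out from 19 and returning at 27: carry out the same rearrangement with ring B open and close ring B last. Ozonolysis of the C5=C6 alkene of 19 (O3, CH2Cl2, −78 °C, then Me2S; the internal alkyne reacts far more slowly) would give keto aldehyde F1, and non-basic methylenation of both carbonyls (Zn, CH2Br2, TiCl4) would give diene F2, with a but-3-en-2-yl arm on C3a and an isopropenyl arm on C6a. F2 is then taken through the chemistry of steps 10 to 13: protoboration to alkenylboronate F3, Suzuki coupling with 4 to trienol F4, oxidation to trienone F5, MeCeCl2 addition to tertiary alkoxide F6 and closure to monocyclic lactone F7. Silyl ketene acetal F8, whose boat is no longer strained by ring B, should rearrange to silyl ester F9 and, after hydrolysis, give seco acid F10. Ring-closing metathesis of F10 (second-generation Grubbs catalyst, CH2Cl2, 40 °C) between the vinyl and isopropenyl arms then forms the C5=C6 alkene and gives 27.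

Step 12 (MeCeCl2 addition). The two flanks of the ketone (C4 and C6a) are both secondary carbons and the nucleophile is small, so facial discrimination may be weak or even reversed, which would deliver the C3 epimer and hence the wrong C1/C7 pair. Fallback, setting out from 17 and returning at 23: exchange the roles of the two carbon groups on C3. MeLi/CeCl3 addition to 17 would give carbinol F11 and Dess–Martin oxidation methyl ketone F12. But-1-ynyllithium/CeCl3 then attacks the same preferred face but delivers the alkynyl group, giving tertiary propargylic alcohol F13 with the complementary C3 configuration. CuCl-catalysed protoboration to alkenylboronate F14 and Suzuki coupling with 4 give the hydroxy ester of 23, which is closed to 24 with KOtBu as in step 12. If one face is clearly preferred, one of the two orders leads to 24; if discrimination is merely weak, the epimers are separated at 24.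

Step 4 (α′-alkylation of the cyclopentenone). Proton transfer between product and enolate, dialkylation and Michael self-condensation of the cross-conjugated enolate may erode the yield. Fallback, setting out from 5 (with 6 and 9) and returning at 11: alkylate the saturated, regiodefined enolate instead. The lithium enolate F15 formed by the 1,4-addition of step 3 is trapped at −78 °C with 9 before any proton transfer, giving the 2,3-trans-3,4-trans cyclopentanone F16, and DBU then eliminates silanol to give 11.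

**Further compounds**

F1 | step 13 | methyl 3-acetyl-4-(1-hydroxypent-2-yn-1-yl)-2,5-dimethyl-6-oxohexanoate | O=C[C@@H](C)[C@H](C(O)C#CCC)[C@H](C(C)=O)C(C)C(=O)OC
F2 | step 13 | methyl 4-(1-hydroxypent-2-yn-1-yl)-2,5-dimethyl-3-(prop-1-en-2-yl)hept-6-enoate | C=C[C@@H](C)[C@H](C(O)C#CCC)[C@H](C(C)=C)C(C)C(=O)OC
F3 | step 13 | methyl 4-[(2Z)-1-hydroxy-3-(4,4,5,5-tetramethyl-1,3,2-dioxaborolan-2-yl)pent-2-en-1-yl]-2,5-dimethyl-3-(prop-1-en-2-yl)hept-6-enoate | C=C[C@@H](C)[C@H](C(O)/C=C(\CC)B1OC(C)(C)C(C)(C)O1)[C@H](C(C)=C)C(C)C(=O)OC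
F4 | step 13 | methyl 4-[(2E,4E,6E)-3-ethyl-1-hydroxy-5-methyl-7-phenylhepta-2,4,6-trien-1-yl]-2,5-dimethyl-3-(prop-1-en-2-yl)hept-6-enoate | C=C[C@@H](C)[C@H](C(O)/C=C(CC)/C=C(C)/C=C/c1ccccc1)[C@H](C(C)=C)C(C)C(=O)OC
F5 | step 13 | methyl 4-[(2E,4E,6E)-3-ethyl-5-methyl-7-phenylhepta-2,4,6-trienoyl]-2,5-dimethyl-3-(prop-1-en-2-yl)hept-6-enoate | C=C[C@@H](C)[C@H](C(=O)/C=C(CC)/C=C(C)/C=C/c1ccccc1)[C@H](C(C)=C)C(C)C(=O)OC
F6 | step 13 | tertiary alkoxide, drawn as the alcohol: methyl 4-[(3E,5E,7E)-4-ethyl-2-hydroxy-6-methyl-8-phenylocta-3,5,7-trien-2-yl]-2,5-dimethyl-3-(prop-1-en-2-yl)hept-6-enoate | C[C@@](O)(/C=C(CC)/C=C(C)/C=C/c1ccccc1)[C@@H]([C@H](C)C=C)[C@H](C(C)=C)C(C)C(=O)OC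
F7 | step 13 | 5-(but-3-en-2-yl)-6-[(1E,3E,5E)-2-ethyl-4-methyl-6-phenylhexa-1,3,5-trien-1-yl]-3,6-dimethyl-4-(prop-1-en-2-yl)oxan-2-one | C[C@]1(/C=C(CC)/C=C(C)/C=C/c2ccccc2)OC(=O)C(C)[C@@H](C(C)=C)[C@@H]1[C@H](C)C=C
F8 | step 13 | trimethylsilyl ketene acetal of F7 | C[C@]1(/C=C(CC)/C=C(C)/C=C/c2ccccc2)OC(O[Si](C)(C)C)=C(C)[C@@H](C(C)=C)[C@@H]1[C@H](C)C=C
F9 | step 13 | trimethylsilyl ester of F10 | CC[C@]1(/C=C(C)/C=C/c2ccccc2)C=C(C)[C@@H]([C@H](C)C=C)[C@H](C(C)=C)[C@@]1(C)C(=O)O[Si](C)(C)C
F10 | step 13 | 5-(but-3-en-2-yl)-2-ethyl-1,4-dimethyl-2-[(1E,3E)-2-methyl-4-phenylbuta-1,3-dien-1-yl]-6-(prop-1-en-2-yl)cyclohex-3-ene-1-carboxylic acid | CC[C@]1(/C=C(C)/C=C/c2ccccc2)C=C(C)[C@@H]([C@H](C)C=C)[C@H](C(C)=C)[C@@]1(C)C(=O)O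
F11 | step 12 | methyl 2-[5-(1-hydroxyethyl)-2,4-dimethylcyclopent-2-en-1-yl]propanoate | CC1=C[C@@H](C)[C@H](C(C)O)[C@H]1C(C)C(=O)OC
F12 | step 12 | methyl 2-(5-acetyl-2,4-dimethylcyclopent-2-en-1-yl)propanoate | CC1=C[C@@H](C)[C@H](C(C)=O)[C@H]1C(C)C(=O)OC
F13 | step 12 | methyl 2-[5-(2-hydroxyhex-3-yn-2-yl)-2,4-dimethylcyclopent-2-en-1-yl]propanoate | C[C@@](O)(C#CCC)[C@H]1[C@H](C)C=C(C)[C@@H]1C(C)C(=O)OC
F14 | step 12 | methyl 2-{5-[(3Z)-2-hydroxy-4-(4,4,5,5-tetramethyl-1,3,2-dioxaborolan-2-yl)hex-3-en-2-yl]-2,4-dimethylcyclopent-2-en-1-yl}propanoate | C[C@@](O)(/C=C(\CC)B2OC(C)(C)C(C)(C)O2)[C@H]1[C@H](C)C=C(C)[C@@H]1C(C)C(=O)OC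
F15 | step 4 | lithium 3-(1,3-dithian-2-yl)-4-[tert-butyl(dimethyl)silyl]oxycyclopent-1-en-1-olate | [Li]OC1=C[C@@H](C2SCCCS2)[C@H](O[Si](C)(C)C(C)(C)C)C1
F16 | step 4 | methyl 2-{2-(1,3-dithian-2-yl)-3-[tert-butyl(dimethyl)silyl]oxy-5-oxocyclopentyl}acetate | O=C1C[C@@H](O[Si](C)(C)C(C)(C)C)[C@H](C2SCCCS2)[C@H]1CC(=O)OC
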